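## The problem

The target, C30H22O16, is a row of five benzene rings joined only by four diaryl ether oxygens. It carries twelve free phenols and no stereocentre, so nothing has to be controlled in space; position and chain length are the whole problem. With the rings lettered A (2,4,6-trihydroxyphenyl end) to E (3,4,5-trihydroxyphenoxy end), each ether oxygen sits on a carbon flanked by two oxygen-bearing carbons (C1 of ring A, C4 of rings B, C and D). Its other bond goes to C1 of the next ring, a carbon flanked by two CH groups. Making these bonds by etherification would mean, four times over, using a 2,6-dioxygenated phenol as nucleophile against an electron-rich, unactivated aryl carbon. Rings B, C and D are the same 3,5-dihydroxy-1,4-phenylenedioxy unit, so the chain has to grow one defined unit at a time, with the oxygen that carries the next ring distinguishable from all others. The free polyphenol (pyrogallol, hydroquinone and phloroglucinol types in one molecule) oxidises readily in air, fastest in base, and ring A is nucleophilic at carbon. The hydroxyls must therefore stay masked to the end and be released under neutral, reducing conditions. The feature that opens a way round the etherification is the substitution pattern of ring C, shared by rings B, D and E. C3, C4 and C5 carry three contiguous oxygens and C2 and C6 are CH, exactly as in a 3,5-dialkoxy-4-pyranone. C1 is an ether carbon between two CH groups, which is the pattern of an aryloxymethylene phosphorus ylide carbon standing in for the pyranone ring oxygen.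

## Retrosynthesis

**End game.** In 39 the last bonds broken are the eleven O–CH2Ph bonds of 38, and before that the single O–Si bond of 37. Benzyl is preferred to methyl because the dodecaphenol 39 would not tolerate a Lewis-acid demethylation and its work-up well, whereas hydrogenolysis frees it without acid or base. 38 and 37 differ from 39 only in protecting groups. The forward steps must cleave Si–O first and then every benzyl ether.

**Ring E.** Ring E of 37 is cut at C1–C2 and C1–C6. C1 stays on the oxygen of the tetramer as the phosphorus-bearing carbon of salt 33, and C2–C6 with their three oxygens become the pyrylium salt 12, the O-silylated form of pyranone 4. The neighbouring cut, the O–C1 aryl ether bond, would ask hindered phenol 31 to couple with an electron-rich aryl electrophile. The chosen cut never makes a bond from oxygen to an aromatic carbon. The precursor has one ring fewer, and the new fragment is an achiral, symmetric five-carbon unit.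

**The relay between rings.** Salt 33 goes back to phenol 31 through its C–P and O–CH2 bonds, with the one-carbon unit coming from dihalomethane 9. Phenol 31 goes back to silyl ether 30 through O–Si. These two operations are the cost of each cycle. The forward reaction must alkylate a hindered phenoxide once with 9 without going on to the symmetrical acetal.

**Ring D.** Ring D of 30 is cut in the same way (C1–C2, C1–C6) to salt 26 and 12. Salt 26 comes from phenol 24, and 24 from silyl ether 23. Because the product of each ring synthesis is, after desilylation, again a 2,6-dioxygenated phenol, the sequence is self-repeating and nothing new is asked of it here.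

**Ring C, the key disconnection.** Ring C of 23 is cut at C1–C2 and C1–C6 to the AB phosphonium salt 19 and pyranone 4, which enters as its silyloxypyrylium triflate 12. This is the step on which the plan rests: a seven-benzyl trimer falls to a five-benzyl dimer and a small symmetric heterocycle. The forward reaction must add the ylide carbon of 19 to C2 of the O-silylated pyranone, not to C4 or to silicon, and must then open the pyran and close the carbocycle by loss of the phosphorus with the old ring oxygen. Two changes strengthen the step from within. The second proton is removed by an added amide base, not by a sacrificial second equivalent of the valuable ylide. The pyranone is silylated completely in a separate operation before it meets any ylide.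

**Ring B.** Salt 19 is traced to phenol 17, silyl ether 16 and the cut C1–C2/C1–C6 of ring B, giving the ring A salt 11 and 12. Salt 11 comes from phenol 8 and 9. This is the smallest case of the ring synthesis and the place where its conditions would be settled.

**Ring A.** Phenol 8 has no hindered ether bond to make, so the unproven ring synthesis is not spent on it. Its C1–O bond is traced to the C1–CHO bond of aldehyde 6 (oxidative aryl migration), and 6 to the commercial trihydroxy aldehyde 5 by cutting three O–benzyl bonds. This is two known steps.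

**Pyrylium salt.** Salt 12 is cut at its O–Si bond to pyranone 4 and the silyl triflate. One batch of 12 is made and drawn on for rings B, C, D and E, so the electrophile is the same defined material in all four ring syntheses and carries no free silylating agent.

**Pyranone.** In 4 the bonds C2–C3 and C5–C6 and one ring O–C bond are cut, giving ketone 1 and two molecules of formate 2. The symmetry of 1 means that both formylations are the same reaction and no regiochemistry arises.

## Roads not taken

**Alternative 1:** Ring D is cut into two acyclic pieces: the ABC aryloxypropiolate A2 and the ring E aryloxyacetoacetate A3. With Mg(OMe)2, C2 of A3 would add to the oxygen-bearing alkyne carbon of A2, and the aryloxymethyl carbon would then close onto the propiolate ester in a Claisen condensation. The result is the pentamer A1 with ring D as a salicylate.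
- Merits: the route is convergent (three rings and one ring are joined while the fifth is formed), the C–C bond formations are enolate chemistry with good precedent for resorcylates, and ring E is attached by a simple phenol alkylation.
- Weak points: A2 is an ynol ether ester of a hindered phenol, hard to make and to handle. After the Michael addition the ABC aryloxide is the leaving group of a vinylogous carbonate and can be expelled, which destroys the bond the step was meant to keep. The A–O–B and B–O–C linkages inside A2 are not addressed at all. The ester must be removed afterwards, and ten methyl ethers must be cleaved with a Lewis acid at the end.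
- Comparison: this road is more convergent and its ring-forming step is closer to known chemistry than the ylide step. The chosen plan makes all four hindered linkages by one repeated operation and ends with a neutral hydrogenolysis.

**Alternative 2:** All four O–C1 bonds are cut at once, back to the capping phenol A6 and four molecules of syringic acid A5. Anodic oxidation would couple each hindered phenoxyl oxygen to the carboxyl-bearing carbon of a syringate radical with decarboxylation. That would give the undecamethyl pentamer A4 in one pot.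
- Merits: it is the shortest route conceivable, the regiochemistry of every new bond is built into the monomer, and the materials are cheap.
- Weak points: chain length is not controlled. A5 oligomerises without the cap, and every chain-end phenol is as oxidisable as the monomer, so a distribution of oligomers of near-identical polarity is expected. Redistribution through quinone ketals and over-oxidation to quinones add to this. Eleven methyl ethers then need a Lewis-acid cleavage on a sensitive polyphenol.
- Comparison: if A4 formed selectively, this road would beat the chosen one by more than ten steps, and that advantage is real. The chosen plan sets against it a single defined, isolable compound after every step.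

**Alternative 3:** Ring C is cut at C3–C4 and traced to pyranone A8. A8 is a derivative of triacetic acid lactone A9 carrying the AB unit on the C4 oxygen and the DE unit on the C6 methyl carbon. Mg(OMe)2 in methanol would open the lactone to a keto ester whose aryloxymethyl ketone carbon closes onto the ester. The product is the pentamer A7 with free hydroxyls at C3 and C5 of ring C.
- Merits: it is the most convergent of all (two rings plus two rings, joined as the middle ring forms), the pyranone-to-benzene isomerisation has precedent, and two hydroxyls appear unprotected.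
- Weak points: the AB aryloxy group on C4 of A8 is again a vinylogous carbonate open to displacement by methoxide. The closure must start from the less acidic aryloxymethyl position in competition with the doubly activated methylene. Both halves still contain a hindered diaryl ether that must come from elsewhere, and the methyl ethers again call for Lewis-acid cleavage.
- Comparison: this road has the shorter linear sequence and a more familiar ring closure. The chosen plan is longer and rests on an untested ylide step, but it solves every ether linkage in the same way.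

Key step: step 9

Assumption: the phosphonium salts are drawn as chlorides; any bromide picked up from bromochloromethane would leave as its sodium salt in the same way and would not change the chemistry.

Shorthand in names: A is the 2,4,6-tris(benzyloxy)phenyl ring. B, C, D and E are 3,5-bis(benzyloxy)-1,4-phenylene rings, each bound through the oxygen on its C1 to the hindered oxygen of the preceding ring and carrying the named group on its C4 oxygen.

## Route

Step 1
Reactants: 1 1,3-bis(benzyloxy)propan-2-one; 2 ethyl formate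
Product: 4 3,5-bis(benzyloxy)-4H-pyran-4-one, via disodium bis-enolate 3 (not isolated)
Conditions: NaH (2.2 equiv), HCO2Et (excess), THF, 0 °C to rt; then aq HCl, EtOH, rt
Reagents that add atoms: none
Why: Crossed Claisen formylation at both α-carbons of the symmetric ketone (the formate cannot enolise and is in excess) gives dienolate 3; acid then closes the bis(hydroxymethylene) ketone to the 4-pyranone with loss of water, the established route from 1,3-disubstituted acetones to 3,5-disubstituted 4-pyranones.

Step 2
Reactants: 5 2,4,6-trihydroxybenzaldehyde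
Product: 6 2,4,6-tris(benzyloxy)benzaldehyde
Conditions: BnBr (3.6 equiv), K2CO3, DMF, 60 °C
Reagents that add atoms: benzyl bromide, BrCc1ccccc1
Why: Williamson ether synthesis; the formyl group lowers the nucleophilicity of the ring carbons, so O-benzylation should outrun the C-benzylation typical of phloroglucinols, and excess bromide with warming serves the two hydrogen-bonded ortho hydroxyls.

Step 3
Reactants: 6 2,4,6-tris(benzyloxy)benzaldehyde
Product: 8 2,4,6-tris(benzyloxy)phenol, via aryl formate 7 (not isolated)
Conditions: mCPBA, CH2Cl2, 0 °C to rt; aq NaHCO3 wash; then K2CO3 (cat.), MeOH, rt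
Reagents that add atoms: 3-chloroperbenzoic acid, OOC(=O)c1cccc(Cl)c1
Why: Baeyer–Villiger oxidation of an electron-rich benzaldehyde (Dakin-type): the trialkoxyaryl group migrates in preference to hydride to give formate 7, and methanolysis frees the phenol only after the peracid has been washed out, so the oxidisable phenol never meets the oxidant.

Step 4
Reactants: 8 2,4,6-tris(benzyloxy)phenol; 9 bromochloromethane
Product: 11 {[2,4,6-tris(benzyloxy)phenoxy]methyl}triphenylphosphonium chloride, via chloromethyl ether 10 (not isolated)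
Conditions: NaH, THF, 0 °C; BrCH2Cl (15 equiv), 60 °C; filter, evaporate; then PPh3, toluene, 90 °C
Reagents that add atoms: triphenylphosphine, c1ccc(cc1)P(c1ccccc1)c1ccccc1
Why: O-Alkylation of a 2,6-disubstituted phenoxide by bromochloromethane with loss of bromide is the known O-chloromethylation of hindered phenols; the large excess of dihalide and the flanking benzyloxy groups hold back the bis(aryloxy)methane. Quaternisation of triphenylphosphine by the α-chloro ether is the standard route to alkoxymethyl- and aryloxymethylphosphonium chlorides.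

Step 5
Reactants: 4 3,5-bis(benzyloxy)-4H-pyran-4-one
Product: 12 3,5-bis(benzyloxy)-4-[(tert-butyldimethylsilyl)oxy]pyrylium trifluoromethanesulfonate
Conditions: TBSOTf (1.05 equiv), CH2Cl2, rt; evaporate under high vacuum, wash with dry pentane; kept under Ar and used as a CH2Cl2 stock solution
Reagents that add atoms: tert-butyldimethylsilyl trifluoromethanesulfonate, CC(C)(C)[Si](C)(C)OS(=O)(=O)C(F)(F)F
Why: O-Silylation of the carbonyl oxygen of a 4-pyranone by a silyl triflate gives the aromatic 4-silyloxypyrylium triflate, a known reaction of 4-pyranones. One batch, stripped of the slight excess of volatile silyl triflate and kept dry, supplies the same electrophile, free of silylating agent, to all four ring syntheses.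

Step 6
Reactants: 11 {[2,4,6-tris(benzyloxy)phenoxy]methyl}triphenylphosphonium chloride; 12 3,5-bis(benzyloxy)-4-[(tert-butyldimethylsilyl)oxy]pyrylium trifluoromethanesulfonate
Product: 16 A–O–B–OSi(t-Bu)Me2 (penta-O-benzyl AB dimer with ring B as its C4 silyl ether), via ylide 13 (not isolated), via 2H-pyran adduct 14 (not isolated), via open-chain ylide aldehyde 15 (not isolated)
Conditions: 11, NaN(SiMe3)2 (1.0 equiv), THF, −78 °C; add 12 (1.0 equiv) in CH2Cl2, −78 °C; then NaN(SiMe3)2 (1.1 equiv), −78 °C to rt
Reagents that add atoms: none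
Why: Proposed new method: as in step 9, ylide 13 should add through carbon to C2 of silyloxypyrylium ion 12, adduct 14 is deprotonated and opens to ylide dienal 15, and a six-membered intramolecular Wittig closure with loss of Ph3PO forms ring B; the closest known reaction type is the conversion of pyrylium salts into benzenes by alkylidenetriphenylphosphoranes, not yet shown for alkoxymethylene ylides or 4-silyloxypyrylium ions. The two stereocentres of 14 form without control and vanish on aromatisation; this smallest case is where the conditions for the later rings would be settled.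

Step 7
Reactants: 16 A–O–B–OSi(t-Bu)Me2
Product: 17 A–O–B–OH (2,6-bis(benzyloxy)-4-[2,4,6-tris(benzyloxy)phenoxy]phenol)
Conditions: Bu4NF, AcOH, THF, 0 °C
Reagents that add atoms: none
Why: Fluoride cleavage of an aryl silyl ether; acetic acid keeps the freed electron-rich phenol protonated and so shields it from air oxidation, and benzyl and diaryl ethers are inert.

Step 8
Reactants: 17 A–O–B–OH; 9 bromochloromethane
Product: 19 A–O–B–OCH2PPh3 chloride (the (aryloxymethyl)triphenylphosphonium chloride of 17), via chloromethyl ether 18 (not isolated)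
Conditions: NaH, THF, 0 °C; BrCH2Cl (15 equiv), 60 °C; filter, evaporate; then PPh3, toluene, 90 °C
Reagents that add atoms: triphenylphosphine, c1ccc(cc1)P(c1ccccc1)c1ccccc1
Why: Same O-chloromethylation of a hindered phenoxide and phosphine quaternisation as in step 4; the phenol oxygen of 17 has the same 2,6-bis(benzyloxy) surroundings as that of 8.

Step 9
Reactants: 19 A–O–B–OCH2PPh3 chloride; 12 3,5-bis(benzyloxy)-4-[(tert-butyldimethylsilyl)oxy]pyrylium trifluoromethanesulfonate
Product: 23 A–O–B–O–C–OSi(t-Bu)Me2 (hepta-O-benzyl ABC trimer with ring C as its C4 silyl ether), via ylide 20 (not isolated), via 2H-pyran adduct 21 (not isolated), via open-chain ylide aldehyde 22 (not isolated)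
Conditions: 19, NaN(SiMe3)2 (1.0 equiv), THF, −78 °C; add 12 (1.0 equiv) in CH2Cl2, −78 °C; then NaN(SiMe3)2 (1.1 equiv), −78 °C to rt
Reagents that add atoms: none
Why: Proposed new method: ylide 20, freed from 19 by one equivalent of NaN(SiMe3)2, should add through carbon to C2 of the 4-silyloxypyrylium ion 12, the position next to the ring oxygen, to give 2H-pyran phosphonium salt 21. The second equivalent of base removes the remaining P–CH proton and the pyran opens (oxa-6π electrocyclic ring opening, equivalently β-elimination of the ring enol oxygen) to ylide dienal 22, in which the old C4=C5 double bond keeps its cis geometry. The ylide carbon then attacks the formyl carbon (old C6) in an intramolecular Wittig olefination, and loss of Ph3PO gives the aromatic ring; C1–C2 and C1–C6 of ring C are the two new skeletal bonds and the pyran oxygen leaves on phosphorus. The closest known reaction type is the conversion of pyrylium salts into benzenes by alkylidenetriphenylphosphoranes, applied to a 4-silyloxypyrylium ion of the kind known from O-silylation of 4-pyranones by silyl triflates; an α-aryloxy ylide and a 3,5-dialkoxypyrylium ion have not been combined in this way. Ring C closes as a six-membered carbocycle by carbonyl olefination (formally a 6π closure of the phosphonium dienolate followed by elimination), and aromatisation makes the closure irreversible. The two stereocentres of 21 arise without control and both become trigonal, so 23 has no stereocentre. The step needs attack at C2 and not at C4 or silicon, and a cisoid arrangement about the old C2=C3 bond of 22: the bulky silyloxy group shields C4 and its own silicon, the preformed salt 12 brings no free silylating agent to the ylide, the C2/C6 symmetry of 12 removes any regiochemical choice, and delocalisation of the ylide into the dienal lets the old C2=C3 bond rotate into the reactive geometry.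

Step 10
Reactants: 23 A–O–B–O–C–OSi(t-Bu)Me2
Product: 24 A–O–B–O–C–OH (hepta-O-benzyl ABC trimer with a free hydroxyl at C4 of ring C)
Conditions: Bu4NF, AcOH, THF, 0 °C
Reagents that add atoms: none
Why: Fluoride cleavage of the aryl silyl ether under buffered conditions, as in step 7.

Step 11
Reactants: 24 A–O–B–O–C–OH; 9 bromochloromethane
Product: 26 A–O–B–O–C–OCH2PPh3 chloride, via chloromethyl ether 25 (not isolated)
Conditions: NaH, THF, 0 °C; BrCH2Cl (15 equiv), 60 °C; filter, evaporate; then PPh3, toluene, 90 °C
Reagents that add atoms: triphenylphosphine, c1ccc(cc1)P(c1ccccc1)c1ccccc1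
Why: O-Chloromethylation of the hindered phenoxide and phosphine quaternisation, as in step 4.

Step 12
Reactants: 26 A–O–B–O–C–OCH2PPh3 chloride; 12 3,5-bis(benzyloxy)-4-[(tert-butyldimethylsilyl)oxy]pyrylium trifluoromethanesulfonate
Product: 30 A–O–B–O–C–O–D–OSi(t-Bu)Me2 (nona-O-benzyl ABCD tetramer with ring D as its C4 silyl ether), via ylide 27 (not isolated), via 2H-pyran adduct 28 (not isolated), via open-chain ylide aldehyde 29 (not isolated)
Conditions: 26, NaN(SiMe3)2 (1.0 equiv), THF, −78 °C; add 12 (1.0 equiv) in CH2Cl2, −78 °C; then NaN(SiMe3)2 (1.1 equiv), −78 °C to rt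
Reagents that add atoms: none
Why: Proposed new method: the sequence of step 9 repeated for ring D (C-attack of ylide 27 at C2 of 12, opening of adduct 28 to ylide dienal 29, six-membered intramolecular Wittig closure with loss of Ph3PO); the closest known reaction type is the pyrylium-to-benzene conversion with alkylidenetriphenylphosphoranes. The reacting end of 26 has the same surroundings as that of 19, and the transient stereocentres of 28 disappear on aromatisation.

Step 13
Reactants: 30 A–O–B–O–C–O–D–OSi(t-Bu)Me2
Product: 31 A–O–B–O–C–O–D–OH (nona-O-benzyl ABCD tetramer with a free hydroxyl at C4 of ring D)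
Conditions: Bu4NF, AcOH, THF, 0 °C
Reagents that add atoms: none
Why: Fluoride cleavage of the aryl silyl ether under buffered conditions, as in step 7.

Step 14
Reactants: 31 A–O–B–O–C–O–D–OH; 9 bromochloromethane
Product: 33 A–O–B–O–C–O–D–OCH2PPh3 chloride, via chloromethyl ether 32 (not isolated)
Conditions: NaH, THF, 0 °C; BrCH2Cl (15 equiv), 60 °C; filter, evaporate; then PPh3, toluene, 90 °C
Reagents that add atoms: triphenylphosphine, c1ccc(cc1)P(c1ccccc1)c1ccccc1
Why: O-Chloromethylation of the hindered phenoxide and phosphine quaternisation, as in step 4.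

Step 15
Reactants: 33 A–O–B–O–C–O–D–OCH2PPh3 chloride; 12 3,5-bis(benzyloxy)-4-[(tert-butyldimethylsilyl)oxy]pyrylium trifluoromethanesulfonate
Product: 37 A–O–B–O–C–O–D–O–E–OSi(t-Bu)Me2 (undeca-O-benzyl pentamer with ring E as its C4 silyl ether), via ylide 34 (not isolated), via 2H-pyran adduct 35 (not isolated), via open-chain ylide aldehyde 36 (not isolated)
Conditions: 33, NaN(SiMe3)2 (1.0 equiv), THF, −78 °C; add 12 (1.0 equiv) in CH2Cl2, −78 °C; then NaN(SiMe3)2 (1.1 equiv), −78 °C to rt
Reagents that add atoms: none
Why: Proposed new method: the sequence of step 9 repeated for ring E (C-attack of ylide 34 at C2 of 12, opening of adduct 35 to ylide dienal 36, six-membered intramolecular Wittig closure with loss of Ph3PO); the closest known reaction type is the pyrylium-to-benzene conversion with alkylidenetriphenylphosphoranes. The transient stereocentres of 35 disappear on aromatisation.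

Step 16
Reactants: 37 A–O–B–O–C–O–D–O–E–OSi(t-Bu)Me2
Product: 38 A–O–B–O–C–O–D–O–E–OH (undeca-O-benzyl pentamer with a free hydroxyl at C4 of ring E)
Conditions: Bu4NF, AcOH, THF, 0 °C
Reagents that add atoms: none
Why: Fluoride cleavage of the aryl silyl ether under buffered conditions, as in step 7; removing silicon before the benzyl groups leaves the last step with only volatile by-products.

Step 17
Reactants: 38 A–O–B–O–C–O–D–O–E–OH
Product: 39 target pentamer (dodecaphenol)
Conditions: H2 (1 atm), 10% Pd/C, THF/MeOH, rt; filter under argon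
Reagents that add atoms: none
Why: Hydrogenolysis of eleven aryl benzyl ethers over palladium on carbon; diaryl ethers and the arene rings are not reduced under these conditions, and the neutral, reducing medium protects the air-sensitive polyphenol until it is isolated.

## Compound list

1 | 1,3-bis(benzyloxy)propan-2-one | O=C(COCc1ccccc1)COCc1ccccc1 | starting material
2 | ethyl formate | CCOC=O | starting material
3 | disodium 2,4-bis(benzyloxy)-3-oxopenta-1,4-diene-1,5-diolate (double-bond geometry not defined) | [Na+].[Na+].[O-]C=C(OCc1ccccc1)C(=O)C(OCc1ccccc1)=C[O-] | intermediate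
4 | 3,5-bis(benzyloxy)-4H-pyran-4-one | O=C1C(OCc2ccccc2)=COC=C1OCc1ccccc1 | intermediate
5 | 2,4,6-trihydroxybenzaldehyde | O=Cc1c(O)cc(O)cc1O | starting material
6 | 2,4,6-tris(benzyloxy)benzaldehyde | O=Cc1c(OCc2ccccc2)cc(OCc2ccccc2)cc1OCc1ccccc1 | intermediate
7 | 2,4,6-tris(benzyloxy)phenyl formate | O=COc1c(OCc2ccccc2)cc(OCc2ccccc2)cc1OCc1ccccc1 | intermediate
8 | 2,4,6-tris(benzyloxy)phenol | Oc1c(OCc2ccccc2)cc(OCc2ccccc2)cc1OCc1ccccc1 | intermediate
9 | bromochloromethane | ClCBr | starting material
10 | 1,3,5-tris(benzyloxy)-2-(chloromethoxy)benzene | O(Cc6ccccc6)c1cc(OCc6ccccc6)c(OCCl)c(OCc6ccccc6)c1 | intermediate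
11 | {[2,4,6-tris(benzyloxy)phenoxy]methyl}triphenylphosphonium chloride | O(Cc6ccccc6)c1cc(OCc6ccccc6)c(OC[P+](c6ccccc6)(c6ccccc6)c6ccccc6)c(OCc6ccccc6)c1.[Cl-] | intermediate
12 | 3,5-bis(benzyloxy)-4-[(tert-butyldimethylsilyl)oxy]pyrylium trifluoromethanesulfonate | CC(C)(C)[Si](C)(C)Oc1c(OCc2ccccc2)c[o+]cc1OCc1ccccc1.[O-]S(=O)(=O)C(F)(F)F | intermediate
13 | {[2,4,6-tris(benzyloxy)phenoxy]methylidene}triphenylphosphorane | O(Cc6ccccc6)c1cc(OCc6ccccc6)c(OC=P(c6ccccc6)(c6ccccc6)c6ccccc6)c(OCc6ccccc6)c1 | intermediate
14 | ring A 2H-pyran adduct: {[3,5-bis(benzyloxy)-4-(tert-butyldimethylsilyloxy)-2H-pyran-2-yl][2,4,6-tris(benzyloxy)phenoxy]methyl}triphenylphosphonium triflate (diastereomer mixture, racemic) | O(Cc6ccccc6)c1cc(OCc6ccccc6)c(OC([P+](c6ccccc6)(c6ccccc6)c6ccccc6)C7OC=C(OCc6ccccc6)C(O[Si](C)(C)C(C)(C)C)=C7OCc6ccccc6)c(OCc6ccccc6)c1.[O-]S(=O)(=O)C(F)(F)F | intermediate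
15 | ring A open-chain ylide aldehyde: (2Z)-2,4-bis(benzyloxy)-3-(tert-butyldimethylsilyloxy)-6-[2,4,6-tris(benzyloxy)phenoxy]-6-(triphenylphosphoranylidene)hexa-2,4-dienal (geometry at C4=C5 not fixed) | O(Cc6ccccc6)c1cc(OCc6ccccc6)c(OC(=P(c6ccccc6)(c6ccccc6)c6ccccc6)C=C(OCc6ccccc6)/C(O[Si](C)(C)C(C)(C)C)=C(OCc6ccccc6)\C=O)c(OCc6ccccc6)c1 | intermediate
16 | A–O–B–OSi(t-Bu)Me2: tert-butyl{2,6-bis(benzyloxy)-4-[2,4,6-tris(benzyloxy)phenoxy]phenoxy}dimethylsilane | O(Cc6ccccc6)c1cc(OCc6ccccc6)c(Oc2cc(OCc6ccccc6)c(O[Si](C)(C)C(C)(C)C)c(OCc6ccccc6)c2)c(OCc6ccccc6)c1 | intermediate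
17 | A–O–B–OH: 2,6-bis(benzyloxy)-4-[2,4,6-tris(benzyloxy)phenoxy]phenol | O(Cc6ccccc6)c1cc(OCc6ccccc6)c(Oc2cc(OCc6ccccc6)c(O)c(OCc6ccccc6)c2)c(OCc6ccccc6)c1 | intermediate
18 | A–O–B–OCH2Cl: 1,3-bis(benzyloxy)-2-(chloromethoxy)-5-[2,4,6-tris(benzyloxy)phenoxy]benzene | O(Cc6ccccc6)c1cc(OCc6ccccc6)c(Oc2cc(OCc6ccccc6)c(OCCl)c(OCc6ccccc6)c2)c(OCc6ccccc6)c1 | intermediate
19 | A–O–B–OCH2PPh3 chloride: ({2,6-bis(benzyloxy)-4-[2,4,6-tris(benzyloxy)phenoxy]phenoxy}methyl)triphenylphosphonium chloride | O(Cc6ccccc6)c1cc(OCc6ccccc6)c(Oc2cc(OCc6ccccc6)c(OC[P+](c6ccccc6)(c6ccccc6)c6ccccc6)c(OCc6ccccc6)c2)c(OCc6ccccc6)c1.[Cl-] | intermediate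
20 | A–O–B–OCH=PPh3: ylide of 19 | O(Cc6ccccc6)c1cc(OCc6ccccc6)c(Oc2cc(OCc6ccccc6)c(OC=P(c6ccccc6)(c6ccccc6)c6ccccc6)c(OCc6ccccc6)c2)c(OCc6ccccc6)c1 | intermediate
21 | AB 2H-pyran adduct: A–O–B–O–CH(PPh3)–[3,5-bis(benzyloxy)-4-(tert-butyldimethylsilyloxy)-2H-pyran-2-yl] triflate (diastereomer mixture, racemic) | O(Cc6ccccc6)c1cc(OCc6ccccc6)c(Oc2cc(OCc6ccccc6)c(OC([P+](c6ccccc6)(c6ccccc6)c6ccccc6)C7OC=C(OCc6ccccc6)C(O[Si](C)(C)C(C)(C)C)=C7OCc6ccccc6)c(OCc6ccccc6)c2)c(OCc6ccccc6)c1.[O-]S(=O)(=O)C(F)(F)F | intermediate
22 | AB open-chain ylide aldehyde: (2Z)-6-(A–O–B–O)-2,4-bis(benzyloxy)-3-(tert-butyldimethylsilyloxy)-6-(triphenylphosphoranylidene)hexa-2,4-dienal (geometry at C4=C5 not fixed) | O(Cc6ccccc6)c1cc(OCc6ccccc6)c(Oc2cc(OCc6ccccc6)c(OC(=P(c6ccccc6)(c6ccccc6)c6ccccc6)C=C(OCc6ccccc6)/C(O[Si](C)(C)C(C)(C)C)=C(OCc6ccccc6)\C=O)c(OCc6ccccc6)c2)c(OCc6ccccc6)c1 | intermediate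
23 | A–O–B–O–C–OSi(t-Bu)Me2: hepta-O-benzyl ABC trimer, ring C C4 tert-butyldimethylsilyl ether | O(Cc6ccccc6)c1cc(OCc6ccccc6)c(Oc2cc(OCc6ccccc6)c(Oc3cc(OCc6ccccc6)c(O[Si](C)(C)C(C)(C)C)c(OCc6ccccc6)c3)c(OCc6ccccc6)c2)c(OCc6ccccc6)c1 | intermediate
24 | A–O–B–O–C–OH: hepta-O-benzyl ABC trimer, free hydroxyl at C4 of ring C | O(Cc6ccccc6)c1cc(OCc6ccccc6)c(Oc2cc(OCc6ccccc6)c(Oc3cc(OCc6ccccc6)c(O)c(OCc6ccccc6)c3)c(OCc6ccccc6)c2)c(OCc6ccccc6)c1 | intermediate
25 | A–O–B–O–C–OCH2Cl: chloromethyl ether of 24 | O(Cc6ccccc6)c1cc(OCc6ccccc6)c(Oc2cc(OCc6ccccc6)c(Oc3cc(OCc6ccccc6)c(OCCl)c(OCc6ccccc6)c3)c(OCc6ccccc6)c2)c(OCc6ccccc6)c1 | intermediate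
26 | A–O–B–O–C–OCH2PPh3 chloride: (aryloxymethyl)triphenylphosphonium chloride of 24 | O(Cc6ccccc6)c1cc(OCc6ccccc6)c(Oc2cc(OCc6ccccc6)c(Oc3cc(OCc6ccccc6)c(OC[P+](c6ccccc6)(c6ccccc6)c6ccccc6)c(OCc6ccccc6)c3)c(OCc6ccccc6)c2)c(OCc6ccccc6)c1.[Cl-] | intermediate
27 | A–O–B–O–C–OCH=PPh3: ylide of 26 | O(Cc6ccccc6)c1cc(OCc6ccccc6)c(Oc2cc(OCc6ccccc6)c(Oc3cc(OCc6ccccc6)c(OC=P(c6ccccc6)(c6ccccc6)c6ccccc6)c(OCc6ccccc6)c3)c(OCc6ccccc6)c2)c(OCc6ccccc6)c1 | intermediate
28 | ABC 2H-pyran adduct: A–O–B–O–C–O–CH(PPh3)–[3,5-bis(benzyloxy)-4-(tert-butyldimethylsilyloxy)-2H-pyran-2-yl] triflate (diastereomer mixture, racemic) | O(Cc6ccccc6)c1cc(OCc6ccccc6)c(Oc2cc(OCc6ccccc6)c(Oc3cc(OCc6ccccc6)c(OC([P+](c6ccccc6)(c6ccccc6)c6ccccc6)C7OC=C(OCc6ccccc6)C(O[Si](C)(C)C(C)(C)C)=C7OCc6ccccc6)c(OCc6ccccc6)c3)c(OCc6ccccc6)c2)c(OCc6ccccc6)c1.[O-]S(=O)(=O)C(F)(F)F | intermediate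
29 | ABC open-chain ylide aldehyde: (2Z)-6-(A–O–B–O–C–O)-2,4-bis(benzyloxy)-3-(tert-butyldimethylsilyloxy)-6-(triphenylphosphoranylidene)hexa-2,4-dienal (geometry at C4=C5 not fixed) | O(Cc6ccccc6)c1cc(OCc6ccccc6)c(Oc2cc(OCc6ccccc6)c(Oc3cc(OCc6ccccc6)c(OC(=P(c6ccccc6)(c6ccccc6)c6ccccc6)C=C(OCc6ccccc6)/C(O[Si](C)(C)C(C)(C)C)=C(OCc6ccccc6)\C=O)c(OCc6ccccc6)c3)c(OCc6ccccc6)c2)c(OCc6ccccc6)c1 | intermediate
30 | A–O–B–O–C–O–D–OSi(t-Bu)Me2: nona-O-benzyl ABCD tetramer, ring D C4 tert-butyldimethylsilyl ether | O(Cc6ccccc6)c1cc(OCc6ccccc6)c(Oc2cc(OCc6ccccc6)c(Oc3cc(OCc6ccccc6)c(Oc4cc(OCc6ccccc6)c(O[Si](C)(C)C(C)(C)C)c(OCc6ccccc6)c4)c(OCc6ccccc6)c3)c(OCc6ccccc6)c2)c(OCc6ccccc6)c1 | intermediate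
31 | A–O–B–O–C–O–D–OH: nona-O-benzyl ABCD tetramer, free hydroxyl at C4 of ring D | O(Cc6ccccc6)c1cc(OCc6ccccc6)c(Oc2cc(OCc6ccccc6)c(Oc3cc(OCc6ccccc6)c(Oc4cc(OCc6ccccc6)c(O)c(OCc6ccccc6)c4)c(OCc6ccccc6)c3)c(OCc6ccccc6)c2)c(OCc6ccccc6)c1 | intermediate
32 | A–O–B–O–C–O–D–OCH2Cl: chloromethyl ether of 31 | O(Cc6ccccc6)c1cc(OCc6ccccc6)c(Oc2cc(OCc6ccccc6)c(Oc3cc(OCc6ccccc6)c(Oc4cc(OCc6ccccc6)c(OCCl)c(OCc6ccccc6)c4)c(OCc6ccccc6)c3)c(OCc6ccccc6)c2)c(OCc6ccccc6)c1 | intermediate
33 | A–O–B–O–C–O–D–OCH2PPh3 chloride: (aryloxymethyl)triphenylphosphonium chloride of 31 | O(Cc6ccccc6)c1cc(OCc6ccccc6)c(Oc2cc(OCc6ccccc6)c(Oc3cc(OCc6ccccc6)c(Oc4cc(OCc6ccccc6)c(OC[P+](c6ccccc6)(c6ccccc6)c6ccccc6)c(OCc6ccccc6)c4)c(OCc6ccccc6)c3)c(OCc6ccccc6)c2)c(OCc6ccccc6)c1.[Cl-] | intermediate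
34 | A–O–B–O–C–O–D–OCH=PPh3: ylide of 33 | O(Cc6ccccc6)c1cc(OCc6ccccc6)c(Oc2cc(OCc6ccccc6)c(Oc3cc(OCc6ccccc6)c(Oc4cc(OCc6ccccc6)c(OC=P(c6ccccc6)(c6ccccc6)c6ccccc6)c(OCc6ccccc6)c4)c(OCc6ccccc6)c3)c(OCc6ccccc6)c2)c(OCc6ccccc6)c1 | intermediate
35 | ABCD 2H-pyran adduct: A–O–B–O–C–O–D–O–CH(PPh3)–[3,5-bis(benzyloxy)-4-(tert-butyldimethylsilyloxy)-2H-pyran-2-yl] triflate (diastereomer mixture, racemic) | O(Cc6ccccc6)c1cc(OCc6ccccc6)c(Oc2cc(OCc6ccccc6)c(Oc3cc(OCc6ccccc6)c(Oc4cc(OCc6ccccc6)c(OC([P+](c6ccccc6)(c6ccccc6)c6ccccc6)C7OC=C(OCc6ccccc6)C(O[Si](C)(C)C(C)(C)C)=C7OCc6ccccc6)c(OCc6ccccc6)c4)c(OCc6ccccc6)c3)c(OCc6ccccc6)c2)c(OCc6ccccc6)c1.[O-]S(=O)(=O)C(F)(F)F | intermediate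
36 | ABCD open-chain ylide aldehyde: (2Z)-6-(A–O–B–O–C–O–D–O)-2,4-bis(benzyloxy)-3-(tert-butyldimethylsilyloxy)-6-(triphenylphosphoranylidene)hexa-2,4-dienal (geometry at C4=C5 not fixed) | O(Cc6ccccc6)c1cc(OCc6ccccc6)c(Oc2cc(OCc6ccccc6)c(Oc3cc(OCc6ccccc6)c(Oc4cc(OCc6ccccc6)c(OC(=P(c6ccccc6)(c6ccccc6)c6ccccc6)C=C(OCc6ccccc6)/C(O[Si](C)(C)C(C)(C)C)=C(OCc6ccccc6)\C=O)c(OCc6ccccc6)c4)c(OCc6ccccc6)c3)c(OCc6ccccc6)c2)c(OCc6ccccc6)c1 | intermediate
37 | A–O–B–O–C–O–D–O–E–OSi(t-Bu)Me2: undeca-O-benzyl pentamer, ring E C4 tert-butyldimethylsilyl ether | O(Cc6ccccc6)c1cc(OCc6ccccc6)c(Oc2cc(OCc6ccccc6)c(Oc3cc(OCc6ccccc6)c(Oc4cc(OCc6ccccc6)c(Oc5cc(OCc6ccccc6)c(O[Si](C)(C)C(C)(C)C)c(OCc6ccccc6)c5)c(OCc6ccccc6)c4)c(OCc6ccccc6)c3)c(OCc6ccccc6)c2)c(OCc6ccccc6)c1 | intermediate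
38 | A–O–B–O–C–O–D–O–E–OH: undeca-O-benzyl pentamer, free hydroxyl at C4 of ring E | O(Cc6ccccc6)c1cc(OCc6ccccc6)c(Oc2cc(OCc6ccccc6)c(Oc3cc(OCc6ccccc6)c(Oc4cc(OCc6ccccc6)c(Oc5cc(OCc6ccccc6)c(O)c(OCc6ccccc6)c5)c(OCc6ccccc6)c4)c(OCc6ccccc6)c3)c(OCc6ccccc6)c2)c(OCc6ccccc6)c1 | intermediate
39 | target: 2-[4-[4-[4-(3,4,5-trihydroxyphenoxy)-3,5-dihydroxyphenoxy]-3,5-dihydroxyphenoxy]-3,5-dihydroxyphenoxy]benzene-1,3,5-triol | Oc1cc(O)c(Oc2cc(O)c(Oc3cc(O)c(Oc4cc(O)c(Oc5cc(O)c(O)c(O)c5)c(O)c4)c(O)c3)c(O)c2)c(O)c1 | target

## Step count and risks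

Total step count: 17. Longest linear sequence: 15 steps (steps 2 to 4 and 6 to 17, from 5); the pyranone branch (steps 1 and 5) joins at step 6, and its product 12 is drawn on again in steps 9, 12 and 15.

**Step 9 (key step).** The most likely failure is transfer of the silyl group from the pyrylium oxygen to the ylide carbon, which returns the pyranone and consumes the ylide; hydrolysis of the moisture-sensitive salt 12 before it reaches the ylide would have the same effect. The second is stalling after the addition: the ring-opened ylide is strongly delocalised into its own dienal and may be too stabilised, or held in the wrong geometry, to close. Fallback by known chemistry, setting out from phenol 17: Ullmann diaryl ether coupling (CuI, copper monoiodide, with picolinic acid and K3PO4 in DMSO at 90 °C) with 2,6-bis(benzyloxy)-4-bromobenzaldehyde F1. F1 would be made from commercial 4-bromo-2,6-difluorobenzaldehyde and sodium benzyloxide by double SNAr. The coupling gives the ABC aldehyde F2. Baeyer–Villiger oxidation with mCPBA gives the ABC formate F3, and methanolysis of F3 returns to the route at phenol 24.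

**Step 15.** The same failure modes apply, made worse by poor solubility and slow deprotonation of the largest salt at low temperature and by crowding around the reacting oxygen of the tetramer. Fallback, setting out from phenol 31: Ullmann coupling under the conditions above with 5-bromo-1,2,3-tris(benzyloxy)benzene F4 (from commercial 5-bromobenzene-1,2,3-triol, benzyl bromide and K2CO3) gives the dodeca-O-benzyl pentamer F5. Hydrogenolysis of F5 over Pd/C returns to the route at the target 39, bypassing 37 and 38.

**Step 12.** Competing silyl transfer to the ylide and incomplete closure of the open-chain intermediate are again the risks, on a substrate already large enough for solubility to matter. Fallback, setting out from phenol 24: Ullmann coupling with F1 gives the ABCD aldehyde F6; Baeyer–Villiger oxidation to the ABCD formate F7 and methanolysis return to the route at phenol 31.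

**Step 6.** This is the first use of an aryloxymethylene ylide with the silyloxypyrylium ion. If the ylide attacks silicon or merely deprotonates, no ring forms at all, and the fault would show here before valuable material is committed. Fallback, setting out from phenol 8: Ullmann coupling with F1 gives the AB aldehyde F8; Baeyer–Villiger oxidation to the AB formate F9 and methanolysis return to the route at phenol 17.

**Step 8 (and its siblings, steps 4, 11 and 14).** The phenoxide may attack its own product, the chloromethyl ether, faster than it attacks the dihalide, draining material into the symmetrical bis(aryloxy)methane. On heating, the α-chloro ether may also hydrolyse or alkylate the electron-rich ring A. Fallback, setting out from phenol 17: alkylation with chloromethyl methyl sulfide (NaH, NaI, DMF) gives the (methylthio)methyl ether F10, which cannot react further with phenoxide. Cleavage of its C–S bond with SO2Cl2 in CH2Cl2 at −78 °C returns to the route at chloromethyl ether 18, which is taken on with PPh3 to 19.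

**Step 17.** Hydrogenolysis of eleven benzyl ethers may stop short, because partly debenzylated material adsorbs on the catalyst or falls out of solution, and the free polyphenol may oxidise during filtration and concentration. Fallback, setting out from 38: non-reductive debenzylation with BCl3 and pentamethylbenzene as benzyl cation scavenger in CH2Cl2 at −78 °C, with a methanol quench. This is homogeneous, spares ring A from C-benzylation, and returns directly to 39 without any new intermediate.

## Further compounds

F1 | step 9 | 2,6-bis(benzyloxy)-4-bromobenzaldehyde | O=Cc1c(OCc2ccccc2)cc(Br)cc1OCc1ccccc1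
F2 | step 9 | ABC aldehyde: hepta-O-benzyl trimer with CHO in place of the C4 oxygen group of ring C | O(Cc6ccccc6)c1cc(OCc6ccccc6)c(Oc2cc(OCc6ccccc6)c(Oc3cc(OCc6ccccc6)c(C=O)c(OCc6ccccc6)c3)c(OCc6ccccc6)c2)c(OCc6ccccc6)c1
F3 | step 9 | ABC formate: formate ester of phenol 24 | O(Cc6ccccc6)c1cc(OCc6ccccc6)c(Oc2cc(OCc6ccccc6)c(Oc3cc(OCc6ccccc6)c(OC=O)c(OCc6ccccc6)c3)c(OCc6ccccc6)c2)c(OCc6ccccc6)c1
F4 | step 15 | 5-bromo-1,2,3-tris(benzyloxy)benzene | Brc1cc(OCc2ccccc2)c(OCc2ccccc2)c(OCc2ccccc2)c1
F5 | step 15 | dodeca-O-benzyl pentamer (all twelve hydroxyls of the target as benzyl ethers) | O(Cc6ccccc6)c1cc(OCc6ccccc6)c(Oc2cc(OCc6ccccc6)c(Oc3cc(OCc6ccccc6)c(Oc4cc(OCc6ccccc6)c(Oc5cc(OCc6ccccc6)c(OCc6ccccc6)c(OCc6ccccc6)c5)c(OCc6ccccc6)c4)c(OCc6ccccc6)c3)c(OCc6ccccc6)c2)c(OCc6ccccc6)c1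
F6 | step 12 | ABCD aldehyde: nona-O-benzyl tetramer with CHO in place of the C4 oxygen group of ring D | O(Cc6ccccc6)c1cc(OCc6ccccc6)c(Oc2cc(OCc6ccccc6)c(Oc3cc(OCc6ccccc6)c(Oc4cc(OCc6ccccc6)c(C=O)c(OCc6ccccc6)c4)c(OCc6ccccc6)c3)c(OCc6ccccc6)c2)c(OCc6ccccc6)c1
F7 | step 12 | ABCD formate: formate ester of phenol 31 | O(Cc6ccccc6)c1cc(OCc6ccccc6)c(Oc2cc(OCc6ccccc6)c(Oc3cc(OCc6ccccc6)c(Oc4cc(OCc6ccccc6)c(OC=O)c(OCc6ccccc6)c4)c(OCc6ccccc6)c3)c(OCc6ccccc6)c2)c(OCc6ccccc6)c1
F8 | step 6 | AB aldehyde: 2,6-bis(benzyloxy)-4-[2,4,6-tris(benzyloxy)phenoxy]benzaldehyde | O(Cc6ccccc6)c1cc(OCc6ccccc6)c(Oc2cc(OCc6ccccc6)c(C=O)c(OCc6ccccc6)c2)c(OCc6ccccc6)c1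
F9 | step 6 | AB formate: formate ester of phenol 17 | O(Cc6ccccc6)c1cc(OCc6ccccc6)c(Oc2cc(OCc6ccccc6)c(OC=O)c(OCc6ccccc6)c2)c(OCc6ccccc6)c1
F10 | step 8 | AB (methylthio)methyl ether: 1,3-bis(benzyloxy)-2-[(methylsulfanyl)methoxy]-5-[2,4,6-tris(benzyloxy)phenoxy]benzene | O(Cc6ccccc6)c1cc(OCc6ccccc6)c(Oc2cc(OCc6ccccc6)c(OCSC)c(OCc6ccccc6)c2)c(OCc6ccccc6)c1
F0 | step 17 | none | none
A1 | alternative 1 | deca-O-methyl pentamer with ring D as 3,5-dihydroxy-2-(methoxycarbonyl) unit | COc1cc(OC)c(Oc2cc(OC)c(Oc3cc(OC)c(Oc4cc(O)c(Oc5cc(OC)c(OC)c(OC)c5)c(O)c4C(=O)OC)c(OC)c3)c(OC)c2)c(OC)c1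
A2 | alternative 1 | methyl 3-(hepta-O-methyl ABC aryloxy)prop-2-ynoate | COc1cc(OC)c(Oc2cc(OC)c(Oc3cc(OC)c(OC#CC(=O)OC)c(OC)c3)c(OC)c2)c(OC)c1
A3 | alternative 1 | methyl 3-oxo-4-(3,4,5-trimethoxyphenoxy)butanoate | COC(=O)CC(=O)COc1cc(OC)c(OC)c(OC)c1
A4 | alternative 2 | undeca-O-methyl pentamer with free hydroxyl at C4 of ring E | COc1cc(OC)c(Oc2cc(OC)c(Oc3cc(OC)c(Oc4cc(OC)c(Oc5cc(OC)c(O)c(OC)c5)c(OC)c4)c(OC)c3)c(OC)c2)c(OC)c1
A5 | alternative 2 | syringic acid (4-hydroxy-3,5-dimethoxybenzoic acid) | COc1cc(cc(OC)c1O)C(O)=O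
A6 | alternative 2 | 2,4,6-trimethoxyphenol | COc1cc(OC)c(O)c(OC)c1
A7 | alternative 3 | deca-O-methyl pentamer with free hydroxyls at C3 and C5 of ring C | COc1cc(OC)c(Oc2cc(OC)c(Oc3cc(O)c(Oc4cc(OC)c(Oc5cc(OC)c(OC)c(OC)c5)c(OC)c4)c(O)c3)c(OC)c2)c(OC)c1
A8 | alternative 3 | 4-(penta-O-methyl AB aryloxy)-6-[(penta-O-methyl DE aryloxy)methyl]-2H-pyran-2-one | COc1cc(OC)c(Oc2cc(OC)c(OC3=CC(=O)OC(COc4cc(OC)c(Oc5cc(OC)c(OC)c(OC)c5)c(OC)c4)=C3)c(OC)c2)c(OC)c1
A9 | alternative 3 | triacetic acid lactone (4-hydroxy-6-methyl-2H-pyran-2-one) | CC1=CC(O)=CC(=O)O1
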